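**Strategy.** Siphonein is assembled from a ring A acid, a stannylated C4 butenolide, the C10 dialdehyde and a ring B C15 unit made from (R)-α-ionone (carotenoid numbering). The route rests on ring A being a masked 4-hydroxy-2,2-dimethylcyclohexanone: C6 is a ketone (later the C5=C6 enol triflate) and the C1 gem-dimethyl carbon makes C2 a neopentyl, β-hydrogen-free and non-enolisable β-metallo ketone. One operation turns an acyclic iodo keto aldehyde into this ring by C2–C3 bond formation and sets C3 under a chiral chromium ligand. A late Stille acylation installs the C8 ketone and joins ring A to the polyene.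

Key step: step 4

Remark: ring A is the 3-hydroxy-β ring (C1–C6) next to the C8 ketone; ring B is the 3'-hydroxy-ε ring.
Remark: (R)-(+)-α-ionone is assumed to be purchasable enantiopure.
Remark: which antipode of the chromium ligand in step 4 gives the 4R alcohol is to be settled in a first experiment; the (S) ligand is written.

Step 1
Reactants: 1 3-bromo-2,2-dimethylpropanoic acid
Product: 2 3-iodo-2,2-dimethylpropanoic acid
Conditions: NaI (3 equiv), 2-butanone, reflux; dilute acid work-up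
Reagents that add atoms: sodium iodide [Na+].[I-]
Why: Finkelstein exchange; direct SN2 at the neopentyl carbon is slow, so the exchange is expected to run with carboxylate participation through a transient β-lactone that iodide reopens at its CH2 carbon.

Step 2
Reactants: 2 3-iodo-2,2-dimethylpropanoic acid; 3 [2-(1,3-dioxolan-2-yl)ethyl]magnesium bromide (commercial THF solution)
Product: 5 5-(1,3-dioxolan-2-yl)-1-iodo-2,2-dimethylpentan-3-one, via 3-iodo-2,2-dimethylpropanoyl chloride 4 (not isolated)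
Conditions: (COCl)2, cat. DMF, CH2Cl2, 20 °C, evaporate; then 3 (1.05 equiv), CuI (5 mol %), THF, −78 °C
Reagents that add atoms: none
Why: Copper-catalysed acylation of a Grignard reagent by an acid chloride should stop at the ketone at −78 °C, and the neopentyl iodide is inert to substitution.

Step 3
Reactants: 5 5-(1,3-dioxolan-2-yl)-1-iodo-2,2-dimethylpentan-3-one
Product: 6 6-iodo-5,5-dimethyl-4-oxohexanal
Conditions: 1 M aq. HCl, THF, 20 °C
Reagents that add atoms: water O
Why: Acid-catalysed acetal hydrolysis; mild conditions should avoid Paal–Knorr furan formation from the 1,4-dicarbonyl compound.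

Step 4
Reactants: 6 6-iodo-5,5-dimethyl-4-oxohexanal
Product: 8 (4R)-4-hydroxy-2,2-dimethylcyclohexan-1-one, via alkylchromium species 7 (not isolated)
Conditions: CrCl2 (3 equiv), (S)-N-[2-(4-isopropyl-4,5-dihydro-1,3-oxazol-2-yl)-6-methylphenyl]methanesulfonamide (3.3 equiv), Et3N (3.3 equiv), cobalt phthalocyanine Co(C32H16N8) (5 mol %), THF, 20 °C; aqueous work-up
Reagents that add atoms: none
Why: Proposed new method: cobalt phthalocyanine abstracts iodine from the neopentyl C2–I bond and divalent chromium captures the C2 radical, so that the ligand-bound alkylchromium 7 (a β-chromio ketone) adds to the C3 aldehyde; the closest known reaction type is the cobalt-catalysed, chromium-mediated enantioselective addition of alkyl iodides to aldehydes (Nozaki–Hiyama–Kishi-type alkylation), known between two molecules and used here within one molecule on a neopentyl iodide. Ring A closes in a 6-exo-trig mode by forming the C2–C3 bond. The only new stereocenter, C3, is set by the chiral oxazoline–sulfonamide ligand on trivalent chromium (reagent control on an achiral substrate). The step needs addition to the aldehyde in preference to the C6 ketone, which the low ketone reactivity of alkylchromium reagents and the strain of the three-membered alternative should secure. It also needs a C2–chromium bond that lives long enough to cyclise, and the quaternary C1 provides this because it offers no β-hydrogen and blocks enolisation between C2 and C6.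

Step 5
Reactants: 8 (4R)-4-hydroxy-2,2-dimethylcyclohexan-1-one
Product: 9 (4R)-4-{[tert-butyl(dimethyl)silyl]oxy}-2,2-dimethylcyclohexan-1-one
Conditions: TBSCl, imidazole, DMF, 20 °C
Reagents that add atoms: tert-butyldimethylsilyl chloride CC(C)(C)[Si](C)(C)Cl
Why: Standard silylation of the secondary alcohol; the stereocenter is untouched.

Step 6
Reactants: 9 (4R)-4-{[tert-butyl(dimethyl)silyl]oxy}-2,2-dimethylcyclohexan-1-one
Product: 11 (4R)-4-{[tert-butyl(dimethyl)silyl]oxy}-2,2,6-trimethylcyclohexan-1-one (C6 epimers), via lithium enolate 10 (not isolated)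
Conditions: LiN(i-Pr)2 (1.1 equiv), THF, −78 °C; MeI, −78 → 0 °C
Reagents that add atoms: iodomethane CI
Why: Kinetic enolate alkylation at the only enolisable position; the new methyl-bearing center is left as an epimer mixture because it becomes sp2 in step 7.

Step 7
Reactants: 11 (4R)-4-{[tert-butyl(dimethyl)silyl]oxy}-2,2,6-trimethylcyclohexan-1-one
Product: 13 (4R)-4-{[tert-butyl(dimethyl)silyl]oxy}-2,6,6-trimethylcyclohex-1-en-1-yl trifluoromethanesulfonate, via potassium enolate 12 (not isolated)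
Conditions: KN(SiMe3)2 (1.2 equiv), THF, −78 → −20 °C; PhNTf2, −78 → 20 °C
Reagents that add atoms: N-phenylbis(trifluoromethanesulfonimide) O=S(=O)(N(c1ccccc1)S(=O)(=O)C(F)(F)F)C(F)(F)F
Why: Enol triflate formation from the only possible enolate fixes the tetrasubstituted C5=C6 double bond of ring A regiospecifically.

Step 8
Reactants: 13 the enol triflate; 14 (2-ethoxy-2-oxoethyl)zinc bromide (commercial solution)
Product: 15 ethyl 2-[(4R)-4-{[tert-butyl(dimethyl)silyl]oxy}-2,6,6-trimethylcyclohex-1-en-1-yl]acetate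
Conditions: Pd2(dba)3 (2.5 mol %), XPhos (10 mol %), THF, 60 °C
Reagents that add atoms: none
Why: Negishi coupling of the alkenyl triflate with a zinc ester enolate (Reformatsky reagent) under a bulky biarylphosphine catalyst should install C7 and C8 without moving the ring double bond.

Step 9
Reactants: 15 the ethyl ester
Product: 16 2-[(4R)-4-{[tert-butyl(dimethyl)silyl]oxy}-2,6,6-trimethylcyclohex-1-en-1-yl]acetic acid
Conditions: LiOH, THF/MeOH/H2O, 40 °C; aq. citric acid
Reagents that add atoms: lithium hydroxide [Li+].[OH-]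
Why: Saponification; the tetrasubstituted endocyclic double bond should not move into conjugation because the exocyclic isomer is strained, and the silyl ether tolerates base.

Step 10
Reactants: 17 4-bromofuran-2(5H)-one
Product: 18 4-(tributylstannyl)furan-2(5H)-one
Conditions: (Bu3Sn)2 (1.1 equiv), Pd(PPh3)4 (5 mol %), toluene, 100 °C
Reagents that add atoms: hexabutylditin CCCC[Sn](CCCC)(CCCC)[Sn](CCCC)(CCCC)CCCC
Why: Palladium-catalysed stannylation of the vinylogous acyl bromide (oxidative addition, transmetalation with the ditin, reductive elimination).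

Step 11
Reactants: 18 4-(tributylstannyl)furan-2(5H)-one
Product: 19 4-(tributylstannyl)-2,5-dihydrofuran-2-ol (lactol, racemic at the hemiacetal carbon)
Conditions: i-Bu2AlH (1.1 equiv), CH2Cl2, −78 °C; neutral aqueous work-up, used at once
Reagents that add atoms: none
Why: Partial lactone reduction stops at the aluminium lactolate at −78 °C; the ring keeps the future C19 oxygen and C11 cis on the C9=C10 bond.

Step 12
Reactants: 20 (R)-α-ionone; 21 triethyl phosphonoacetate
Product: 23 ethyl (2E,4E)-3-methyl-5-[(1R)-2,6,6-trimethylcyclohex-2-en-1-yl]penta-2,4-dienoate, via sodium phosphonate carbanion 22 (not isolated)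
Conditions: NaH, THF, 0 → 50 °C; chromatography to remove the 2Z isomer
Reagents that add atoms: none
Why: Horner–Wadsworth–Emmons olefination of the methyl ketone, E-selective at the new C9'=C10' bond; the C6' stereocenter comes from 20 and is not touched.

Step 13
Reactants: 23 the C15 ester
Product: 24 ethyl (2E,4E)-3-methyl-5-[(1R)-2,6,6-trimethyl-4-oxocyclohex-2-en-1-yl]penta-2,4-dienoate
Conditions: Mn(OAc)3·2H2O (10 mol %), t-BuOOH (5 equiv), 3 Å molecular sieves, EtOAc, 20 °C
Reagents that add atoms: tert-butyl hydroperoxide CC(C)(C)OO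
Why: Radical allylic oxidation of the ring CH2 next to the trisubstituted C4'=C5' bond; base-free conditions should spare the doubly allylic C6' stereocenter.

Step 14
Reactants: 24 the ring B enone
Product: 25 ethyl (2E,4E)-5-[(1R,4R)-4-hydroxy-2,6,6-trimethylcyclohex-2-en-1-yl]-3-methylpenta-2,4-dienoate
Conditions: (S)-2-methyl-CBS-oxazaborolidine (0.5 equiv), BH3·SMe2 (0.7 equiv), THF, −30 °C; MeOH, then aqueous work-up
Reagents that add atoms: none
Why: Corey–Bakshi–Shibata reduction, 1,2-selective on the β,β-disubstituted enone; the (S) catalyst should deliver hydride to the face that gives the 3'R carbinol (alkenyl carbon as the large group), trans to the C6' side chain.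

Step 15
Reactants: 25 the ring B allylic alcohol
Product: 26 ethyl (2E,4E)-5-[(1R,4R)-4-{[tert-butyl(dimethyl)silyl]oxy}-2,6,6-trimethylcyclohex-2-en-1-yl]-3-methylpenta-2,4-dienoate
Conditions: TBSCl, imidazole, DMF, 20 °C
Reagents that add atoms: tert-butyldimethylsilyl chloride CC(C)(C)[Si](C)(C)Cl
Why: Standard silylation; it protects the acid-sensitive allylic C3' oxygen for the following steps.

Step 16
Reactants: 26 the silylated C15 ester
Product: 27 (2E,4E)-5-[(1R,4R)-4-{[tert-butyl(dimethyl)silyl]oxy}-2,6,6-trimethylcyclohex-2-en-1-yl]-3-methylpenta-2,4-dien-1-ol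
Conditions: i-Bu2AlH (2.5 equiv), CH2Cl2, −78 °C
Reagents that add atoms: none
Why: 1,2-Reduction of the dienoate to the allylic alcohol by an aluminium hydride.

Step 17
Reactants: 27 the C15 dienol
Product: 28 {(2E,4E)-5-[(1R,4R)-4-{[tert-butyl(dimethyl)silyl]oxy}-2,6,6-trimethylcyclohex-2-en-1-yl]-3-methylpenta-2,4-dien-1-yl}triphenylphosphonium bromide
Conditions: PPh3·HBr (1.05 equiv), CH2Cl2, 0 → 20 °C
Reagents that add atoms: triphenylphosphine hydrobromide [Br-].[PH+](c1ccccc1)(c1ccccc1)c1ccccc1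
Why: Phosphonium salt formation; the dienylic alcohol ionises under mild acid and PPh3 traps the cation at the terminal carbon, while the silyl ether holds the allylic C3' oxygen.

Step 18
Reactants: 28 the C15 phosphonium bromide; 29 (2E,4E,6E)-2,7-dimethylocta-2,4,6-trienedial (3 equiv)
Product: 31 (2E,4E,6E,8E,10E,12E)-13-[(1R,4R)-4-{[tert-butyl(dimethyl)silyl]oxy}-2,6,6-trimethylcyclohex-2-en-1-yl]-2,7,11-trimethyltrideca-2,4,6,8,10,12-hexaenal, via C15 phosphorus ylide 30 (not isolated)
Conditions: NaOMe (1.05 equiv), MeOH/CH2Cl2, 0 → 20 °C; then heptane, 80 °C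
Reagents that add atoms: none
Why: Wittig olefination with excess dialdehyde for mono-condensation; the semistabilised ylide should give an E/Z mixture at C11'=C12' that is equilibrated thermally to E.

Step 19
Reactants: 31 the C25 aldehyde
Product: 32 (2E,4E,6E,8E,10E,12E)-13-[(1R,4R)-4-{[tert-butyl(dimethyl)silyl]oxy}-2,6,6-trimethylcyclohex-2-en-1-yl]-2,7,11-trimethyltrideca-2,4,6,8,10,12-hexaen-1-ol
Conditions: NaBH4, MeOH/THF, 0 °C
Reagents that add atoms: none
Why: 1,2-Reduction of the polyenal by borohydride.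

Step 20
Reactants: 32 the C25 alcohol
Product: 33 {(2E,4E,6E,8E,10E,12E)-13-[(1R,4R)-4-{[tert-butyl(dimethyl)silyl]oxy}-2,6,6-trimethylcyclohex-2-en-1-yl]-2,7,11-trimethyltrideca-2,4,6,8,10,12-hexaen-1-yl}triphenylphosphonium bromide
Conditions: PPh3·HBr (1.05 equiv), CH2Cl2, 0 °C
Reagents that add atoms: triphenylphosphine hydrobromide [Br-].[PH+](c1ccccc1)(c1ccccc1)c1ccccc1
Why: Phosphonium salt formation from the polyenylic alcohol, as in step 17.

Step 21
Reactants: 33 the C25 phosphonium bromide; 19 4-(tributylstannyl)-2,5-dihydrofuran-2-ol (1.5 equiv)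
Product: 35 (2E,4E,6E,8E,10E,12E,14E,16E)-17-[(1R,4R)-4-{[tert-butyl(dimethyl)silyl]oxy}-2,6,6-trimethylcyclohex-2-en-1-yl]-6,11,15-trimethyl-2-(tributylstannyl)heptadeca-2,4,6,8,10,12,14,16-octaen-1-ol, via C25 phosphorus ylide 34 (not isolated)
Conditions: NaN(SiMe3)2 (1.0 equiv), THF, −78 °C; 19 premixed with NaN(SiMe3)2 (1.5 equiv), −78 → 20 °C; then heptane, 80 °C, dark
Reagents that add atoms: none
Why: Wittig olefination of the ring-opened lactol (hydroxy enal) forms C11=C12 and frees the C19 hydroxyl; the butenolide origin fixes C19 cis to C11 on C9=C10, and the 11Z isomer is equilibrated thermally.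

Step 22
Reactants: 35 the stannyl octaenol; 36 (2E)-dodec-2-enoic acid
Product: 37 (2E,4E,6E,8E,10E,12E,14E,16E)-17-[(1R,4R)-4-{[tert-butyl(dimethyl)silyl]oxy}-2,6,6-trimethylcyclohex-2-en-1-yl]-6,11,15-trimethyl-2-(tributylstannyl)heptadeca-2,4,6,8,10,12,14,16-octaen-1-yl (2E)-dodec-2-enoate
Conditions: N,N'-diisopropylcarbodiimide, DMAP (cat.), CH2Cl2, 0 °C
Reagents that add atoms: none
Why: Steglich esterification of the only free hydroxyl; catalytic DMAP at 0 °C should limit deconjugation of the enoic acid.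

Step 23
Reactants: 37 the stannyl ester; 16 the ring A acid (1.5 equiv)
Product: 39 (3R,3'R,6'R)-3,3'-bis{[tert-butyl(dimethyl)silyl]oxy}-8-oxo-7,8-dihydro-β,ε-caroten-19-yl (2E)-dodec-2-enoate, via ring A acid chloride 38 (not isolated)
Conditions: 16, 1-chloro-N,N,2-trimethylprop-1-en-1-amine, CH2Cl2, 0 °C; then 37, Pd2(dba)3 (5 mol %), tri(2-furyl)phosphine (20 mol %), CO (1 atm), THF, 45 °C
Reagents that add atoms: none
Why: Stille acylation (Migita–Kosugi–Stille coupling of an acid chloride with an alkenylstannane) should form the C8–C9 bond with retention of the C9=C10 geometry under neutral conditions, the CO atmosphere keeping the β,γ-unsaturated acylpalladium from losing CO.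

Step 24
Reactants: 39 the bis-silyl ether
Product: 40 siphonein, (3R,3'R,6'R)-3,3'-dihydroxy-8-oxo-7,8-dihydro-β,ε-caroten-19-yl (2E)-dodec-2-enoate
Conditions: HF·pyridine, excess pyridine, THF, 0 → 20 °C; crystallisation in the dark
Reagents that add atoms: none
Why: Buffered fluoride cleavage of both silyl ethers should spare the two esters, the β,γ-unsaturated ketone and the allylic C3' alcohol.

**Compound list**

1 | 3-bromo-2,2-dimethylpropanoic acid | OC(=O)C(C)(C)CBr | starting material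
2 | 3-iodo-2,2-dimethylpropanoic acid | OC(=O)C(C)(C)CI | intermediate
3 | [2-(1,3-dioxolan-2-yl)ethyl]magnesium bromide | Br[Mg]CCC1OCCO1 | starting material
4 | 3-iodo-2,2-dimethylpropanoyl chloride | ClC(=O)C(C)(C)CI | intermediate
5 | 5-(1,3-dioxolan-2-yl)-1-iodo-2,2-dimethylpentan-3-one | ICC(C)(C)C(=O)CCC1OCCO1 | intermediate
6 | 6-iodo-5,5-dimethyl-4-oxohexanal | ICC(C)(C)C(=O)CCC=O | intermediate
7 | (2,2-dimethyl-3,6-dioxohexyl)chromium dichloride, chiral ligand on chromium not drawn | Cl[Cr](Cl)CC(C)(C)C(=O)CCC=O | intermediate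
8 | (4R)-4-hydroxy-2,2-dimethylcyclohexan-1-one | O=C1CC[C@@H](O)CC1(C)C | intermediate
9 | (4R)-4-{[tert-butyl(dimethyl)silyl]oxy}-2,2-dimethylcyclohexan-1-one | O=C1CC[C@@H](O[Si](C)(C)C(C)(C)C)CC1(C)C | intermediate
10 | lithium enolate of 9 | [Li+].[O-]C1=CC[C@@H](O[Si](C)(C)C(C)(C)C)CC1(C)C | intermediate
11 | (4R)-4-{[tert-butyl(dimethyl)silyl]oxy}-2,2,6-trimethylcyclohexan-1-one, C6 epimer mixture | CC1C[C@@H](O[Si](C)(C)C(C)(C)C)CC(C)(C)C1=O | intermediate
12 | potassium enolate of 11 | [K+].[O-]C1=C(C)C[C@@H](O[Si](C)(C)C(C)(C)C)CC1(C)C | intermediate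
13 | (4R)-4-{[tert-butyl(dimethyl)silyl]oxy}-2,6,6-trimethylcyclohex-1-en-1-yl trifluoromethanesulfonate | FC(F)(F)S(=O)(=O)OC1=C(C)C[C@@H](O[Si](C)(C)C(C)(C)C)CC1(C)C | intermediate
14 | (2-ethoxy-2-oxoethyl)zinc bromide | CCOC(=O)C[Zn]Br | starting material
15 | ethyl 2-[(4R)-4-{[tert-butyl(dimethyl)silyl]oxy}-2,6,6-trimethylcyclohex-1-en-1-yl]acetate | CCOC(=O)CC1=C(C)C[C@@H](O[Si](C)(C)C(C)(C)C)CC1(C)C | intermediate
16 | 2-[(4R)-4-{[tert-butyl(dimethyl)silyl]oxy}-2,6,6-trimethylcyclohex-1-en-1-yl]acetic acid | OC(=O)CC1=C(C)C[C@@H](O[Si](C)(C)C(C)(C)C)CC1(C)C | intermediate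
17 | 4-bromofuran-2(5H)-one | O=C1C=C(Br)CO1 | starting material
18 | 4-(tributylstannyl)furan-2(5H)-one | CCCC[Sn](CCCC)(CCCC)C1=CC(=O)OC1 | intermediate
19 | 4-(tributylstannyl)-2,5-dihydrofuran-2-ol | CCCC[Sn](CCCC)(CCCC)C1=CC(O)OC1 | intermediate
20 | (R)-α-ionone, (3E)-4-[(1R)-2,6,6-trimethylcyclohex-2-en-1-yl]but-3-en-2-one | CC(=O)/C=C/[C@H]1C(C)=CCCC1(C)C | starting material
21 | triethyl phosphonoacetate | CCOC(=O)CP(=O)(OCC)OCC | starting material
22 | sodium salt of 21 (phosphonate carbanion) | [Na+].CCOC(=O)[CH-]P(=O)(OCC)OCC | intermediate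
23 | ethyl (2E,4E)-3-methyl-5-[(1R)-2,6,6-trimethylcyclohex-2-en-1-yl]penta-2,4-dienoate | CCOC(=O)/C=C(C)/C=C/[C@H]1C(C)=CCCC1(C)C | intermediate
24 | ethyl (2E,4E)-3-methyl-5-[(1R)-2,6,6-trimethyl-4-oxocyclohex-2-en-1-yl]penta-2,4-dienoate | CCOC(=O)/C=C(C)/C=C/[C@H]1C(C)=CC(=O)CC1(C)C | intermediate
25 | ethyl (2E,4E)-5-[(1R,4R)-4-hydroxy-2,6,6-trimethylcyclohex-2-en-1-yl]-3-methylpenta-2,4-dienoate | CCOC(=O)/C=C(C)/C=C/[C@H]1C(C)=C[C@H](O)CC1(C)C | intermediate
26 | ethyl (2E,4E)-5-[(1R,4R)-4-{[tert-butyl(dimethyl)silyl]oxy}-2,6,6-trimethylcyclohex-2-en-1-yl]-3-methylpenta-2,4-dienoate | CCOC(=O)/C=C(C)/C=C/[C@H]1C(C)=C[C@H](O[Si](C)(C)C(C)(C)C)CC1(C)C | intermediate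
27 | (2E,4E)-5-[(1R,4R)-4-{[tert-butyl(dimethyl)silyl]oxy}-2,6,6-trimethylcyclohex-2-en-1-yl]-3-methylpenta-2,4-dien-1-ol | OC/C=C(C)/C=C/[C@H]1C(C)=C[C@H](O[Si](C)(C)C(C)(C)C)CC1(C)C | intermediate
28 | C15 phosphonium bromide from 27 | [Br-].c1ccccc1[P+](c1ccccc1)(c1ccccc1)C/C=C(C)/C=C/[C@H]1C(C)=C[C@H](O[Si](C)(C)C(C)(C)C)CC1(C)C | intermediate
29 | (2E,4E,6E)-2,7-dimethylocta-2,4,6-trienedial | O=C/C(C)=C/C=C/C=C(C)/C=O | starting material
30 | C15 phosphorus ylide from 28 | c1ccccc1P(c1ccccc1)(c1ccccc1)=C/C=C(C)/C=C/[C@H]1C(C)=C[C@H](O[Si](C)(C)C(C)(C)C)CC1(C)C | intermediate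
31 | C25 aldehyde, (2E,4E,6E,8E,10E,12E)-13-[(1R,4R)-4-silyloxy-2,6,6-trimethylcyclohex-2-en-1-yl]-2,7,11-trimethyltrideca-2,4,6,8,10,12-hexaenal | O=C/C(C)=C/C=C/C=C(C)/C=C/C=C(C)/C=C/[C@H]1C(C)=C[C@H](O[Si](C)(C)C(C)(C)C)CC1(C)C | intermediate
32 | C25 alcohol, the hexaen-1-ol from 31 | OC/C(C)=C/C=C/C=C(C)/C=C/C=C(C)/C=C/[C@H]1C(C)=C[C@H](O[Si](C)(C)C(C)(C)C)CC1(C)C | intermediate
33 | C25 phosphonium bromide from 32 | [Br-].c1ccccc1[P+](c1ccccc1)(c1ccccc1)C/C(C)=C/C=C/C=C(C)/C=C/C=C(C)/C=C/[C@H]1C(C)=C[C@H](O[Si](C)(C)C(C)(C)C)CC1(C)C | intermediate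
34 | C25 phosphorus ylide from 33 | c1ccccc1P(c1ccccc1)(c1ccccc1)=C/C(C)=C/C=C/C=C(C)/C=C/C=C(C)/C=C/[C@H]1C(C)=C[C@H](O[Si](C)(C)C(C)(C)C)CC1(C)C | intermediate
35 | stannyl octaenol, (2E,4E,6E,8E,10E,12E,14E,16E)-17-[(1R,4R)-4-silyloxy-2,6,6-trimethylcyclohex-2-en-1-yl]-6,11,15-trimethyl-2-(tributylstannyl)heptadeca-2,4,6,8,10,12,14,16-octaen-1-ol | OC\C(=C/C=C/C(C)=C/C=C/C=C(C)/C=C/C=C(C)/C=C/[C@H]1C(C)=C[C@H](O[Si](C)(C)C(C)(C)C)CC1(C)C)[Sn](CCCC)(CCCC)CCCC | intermediate
36 | (2E)-dodec-2-enoic acid | CCCCCCCCC/C=C/C(=O)O | starting material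
37 | (2E)-dodec-2-enoate of 35 | CCCCCCCCC/C=C/C(=O)OC\C(=C/C=C/C(C)=C/C=C/C=C(C)/C=C/C=C(C)/C=C/[C@H]1C(C)=C[C@H](O[Si](C)(C)C(C)(C)C)CC1(C)C)[Sn](CCCC)(CCCC)CCCC | intermediate
38 | 2-[(4R)-4-{[tert-butyl(dimethyl)silyl]oxy}-2,6,6-trimethylcyclohex-1-en-1-yl]acetyl chloride | ClC(=O)CC1=C(C)C[C@@H](O[Si](C)(C)C(C)(C)C)CC1(C)C | intermediate
39 | siphonein 3,3'-bis(tert-butyldimethylsilyl) ether | CCCCCCCCC/C=C/C(=O)OC\C(=C/C=C/C(C)=C/C=C/C=C(C)/C=C/C=C(C)/C=C/[C@H]1C(C)=C[C@H](O[Si](C)(C)C(C)(C)C)CC1(C)C)C(=O)CC1=C(C)C[C@@H](O[Si](C)(C)C(C)(C)C)CC1(C)C | intermediate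
40 | siphonein, (3R,3'R,6'R)-3,3'-dihydroxy-8-oxo-7,8-dihydro-β,ε-caroten-19-yl (2E)-dodec-2-enoate | CCCCCCCCC/C=C/C(=O)OC\C(=C/C=C/C(C)=C/C=C/C=C(C)/C=C/C=C(C)/C=C/[C@H]1C(C)=C[C@H](O)CC1(C)C)C(=O)CC1=C(C)C[C@@H](O)CC1(C)C | target

**Totals.** 24 steps. Longest linear sequence: 13 steps (steps 12 to 24, from 20). Ring A branch: steps 1 to 9, joined in step 23.

**Steps most likely to fail**

Step 4 (Proposed new method). The alkylchromium may be protonated before it adds, giving simple deiodination. The chelated β-chromio ketone may be too unreactive. The ligand may give poor facial selectivity at the aldehyde. The fallback separates ring closure from stereocontrol, sets out from 6 and returns at 8. A tin hydride radical cyclisation (Bu3SnH, AIBN, benzene, 80 °C, slow addition) should close the ring by 6-exo attack of the C2 radical on the aldehyde, giving racemic 4-hydroxy-2,2-dimethylcyclohexan-1-one F1. Lipase-catalysed kinetic resolution (Candida antarctica lipase B, vinyl acetate, MTBE) should acylate the R alcohol preferentially, giving (1R)-3,3-dimethyl-4-oxocyclohexyl acetate F2. F2 is separated from the S alcohol and methanolysed (K2CO3, MeOH) to 8.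

Step 23. The β,γ-unsaturated acylpalladium may lose CO to an allylpalladium species. The hindered α-substituted alkenylstannane may transmetalate too slowly, so that protodestannylation or ionisation of the neighbouring allylic ester takes over. The fallback makes the C8–C9 bond at the alcohol oxidation level, sets out from 37 and 15, and returns at 39. Iododestannylation of 37 (I2, CH2Cl2, −78 °C) should give the 2-iodo analogue of 37, alkenyl iodide F3. Ester 15 is reduced (i-Bu2AlH, CH2Cl2, −78 °C) to 2-[(4R)-4-{[tert-butyl(dimethyl)silyl]oxy}-2,6,6-trimethylcyclohex-1-en-1-yl]acetaldehyde F4. Nozaki–Hiyama–Kishi coupling of F3 with F4 (CrCl2, catalytic NiCl2, DMSO/THF) should give the 8-hydroxy analogue of 39 as an epimer mixture, carbinol F5. Oxidation with Dess–Martin periodinane (NaHCO3, CH2Cl2) then leads to 39.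

Step 21. Lactol 19 may dehydrate to the stannylfuran before it opens, and the semistabilised ylide may give an 11E/11Z mixture that does not equilibrate cleanly. The fallback avoids the lactol, sets out from 31 and returns at 35; steps 10, 11, 19 and 20 then fall away. Takai olefination of 31 (CHI3, CrCl2, THF) should give the all-E C26 alkenyl iodide F6. Sonogashira coupling with prop-2-yn-1-ol (Pd(PPh3)4, CuI, i-Pr2NH) should give the heptaenynol F7. Palladium-catalysed syn-hydrostannation (Bu3SnH, PdCl2(PPh3)2, THF) should place tin on the carbon next to the carbinol, which gives 35; the regioselectivity of this addition is the weak point of the fallback.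

Further compounds
F1 | step 4 | racemic 4-hydroxy-2,2-dimethylcyclohexan-1-one | O=C1CCC(O)CC1(C)C
F2 | step 4 | (1R)-3,3-dimethyl-4-oxocyclohexyl acetate | O=C1CC[C@@H](OC(C)=O)CC1(C)C
F3 | step 23 | 2-iodo analogue of 37 (iodine in place of tributylstannyl) | CCCCCCCCC/C=C/C(=O)OC\C(=C/C=C/C(C)=C/C=C/C=C(C)/C=C/C=C(C)/C=C/[C@H]1C(C)=C[C@H](O[Si](C)(C)C(C)(C)C)CC1(C)C)I
F4 | step 23 | 2-[(4R)-4-{[tert-butyl(dimethyl)silyl]oxy}-2,6,6-trimethylcyclohex-1-en-1-yl]acetaldehyde | O=CCC1=C(C)C[C@@H](O[Si](C)(C)C(C)(C)C)CC1(C)C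
F5 | step 23 | 8-hydroxy analogue of 39 (C8 epimers) | CCCCCCCCC/C=C/C(=O)OC\C(=C/C=C/C(C)=C/C=C/C=C(C)/C=C/C=C(C)/C=C/[C@H]1C(C)=C[C@H](O[Si](C)(C)C(C)(C)C)CC1(C)C)C(O)CC1=C(C)C[C@@H](O[Si](C)(C)C(C)(C)C)CC1(C)C
F6 | step 21 | (1E,3E,5E,7E,9E,11E,13E)-1-iodo-3,8,12-trimethyl-14-[(1R,4R)-4-silyloxy-2,6,6-trimethylcyclohex-2-en-1-yl]tetradeca-1,3,5,7,9,11,13-heptaene | I/C=C/C(C)=C/C=C/C=C(C)/C=C/C=C(C)/C=C/[C@H]1C(C)=C[C@H](O[Si](C)(C)C(C)(C)C)CC1(C)C
F7 | step 21 | (4E,6E,8E,10E,12E,14E,16E)-6,11,15-trimethyl-17-[(1R,4R)-4-silyloxy-2,6,6-trimethylcyclohex-2-en-1-yl]heptadeca-4,6,8,10,12,14,16-heptaen-2-yn-1-ol | OCC#C/C=C/C(C)=C/C=C/C=C(C)/C=C/C=C(C)/C=C/[C@H]1C(C)=C[C@H](O[Si](C)(C)C(C)(C)C)CC1(C)C
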